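**Remark on the chemistry:** carotenoid numbering is used in the text (ring C1–C6, chain C7–C15, primes for the second half). In the systematic names of the C15 intermediates, carotenoid C4 is ring position 3 and C6 is ring position 1. The SMILES and the name agree on S at C6 and C6′ and on an all-E chain; that structure is the target.

## The problem

1. The target is a C2-symmetric C40 hydrocarbon: an all-E nonaene chain (C7 to C7′, four methyl branches) ending on both sides in a 2,6,6-trimethylcyclohex-2-enyl (ε) ring.
2. Its only stereocentres are C6 and C6′. Each is a ring CH that is doubly allylic (ring C4=C5 on one side, chain C7=C8 on the other) and sits next to the quaternary C1.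
3. The two centres lie nineteen bonds apart, so neither can control the other; each must be set on its own, with the same sense.
4. The ring double bond is in the non-conjugated position. Acid or base that reaches C6–H moves it to C5=C6 (β ring), the more stable position, and erases the stereocentre, so configuration and double-bond position depend on the same hydrogen.
5. The product has no heteroatom to direct anything, and the polyene does not survive strong acid, electrophiles, or light with oxygen.
6. The chain is the lesser problem, provided it is joined from E-configured blocks and the last-formed double bonds can be equilibrated to E.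
7. The feature that opens the key step: C6 carries hydrogen and is the far end of the allyl triad C4–C5(CH3)=C6 of a β ring. An ε ring is therefore what results when hydride replaces a C4 substituent of a 4-oxygenated β ring with allylic transposition, and a C4 carbinol is easy to set by ketone reduction.

## Retrosynthesis

**Cut 1 (C11=C12 and C11′=C12′).** Target 18 is divided into two molecules of the C15 phosphonium salt 13 and the commercial C10 dialdehyde 14.
- For this cut: the C2 axis allows three components to be joined in one operation, and 14 brings three E double bonds ready-made.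
- Against the neighbours: a cut at C7=C8 would need an aldehyde with the stereocentre α to the formyl group; a cut at C15=C15′ would need a C20 half.
- Simplification: 13 holds one ring, one stereocentre and two E double bonds.
- Forward demand: a base that does not touch C6–H, and a way to bring the new disubstituted double bonds to E.

**Cut 2 (C11–P, then the oxidation level of C11).** Salt 13 comes from the primary dienyl alcohol 12, and 12 from the ester 11 by hydride reduction.
- For this cut: the ester is the group that is wanted at the key step (see cut 3), and its removal costs one step.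
- Forward demand: 13 must form without migration of the ring double bond.

**Cut 3 (C6–H bond and position of the ring double bond; key step).** Ester 11 is traced to the (4R)-4-hydroxy-β-ring ester 6 and the sulfonylhydrazone 7.
- Forward reaction: nitrogen replaces oxygen at C4 with inversion; the allylic diazene 10 then passes its N–H hydrogen to C6 in a retro-ene step while the nitrogen atoms leave.
- For this cut: one operation sets C6, places the double bond at C4=C5 against the thermodynamic preference, and works on a substrate that already carries the E,E-dienoate.
- Against the neighbours: forming C6–C7 or protonating a C6 enolate leaves the double-bond position open. The same step on the C13 ketone 1 level would have two ketones to tell apart at the reduction. On a full polyene the C4 leaving group would ionise.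
- Simplification: 6 has an achiral β ring and a single carbinol stereocentre.
- Forward demand: clean SN2 inversion at C4, and suprafacial hydrogen delivery to C6.

**Cut 4 (C4–H, then C4=O).** Carbinol 6 comes from enone 5 by catalytic enantioselective reduction, and 5 from the β-ring ester 4 by allylic oxidation of the ring CH2 at C4.
- For this cut: the ester is inert to the reductant, so only one carbonyl group is reduced.
- Forward demand: the enone branch and the CH2 branch of the ketone must be told apart, and C4 must be the most reactive allylic position of 4.

**Cut 5 (C9=C10).** Ester 4 comes from β-ionone 1 and phosphonate 2 by Horner–Wadsworth–Emmons olefination. Compound 1 brings the ring, all three ring methyl groups and the E double bond C7=C8.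

## Roads not taken

**Alternative 1:** the most obvious route. The cut is the same C11=C12/C11′=C12′ pair, but the ring stereocentre is obtained by sorting rather than by synthesis.
- Forward key step: classical resolution of racemic α-ionone A1 through diastereomeric derivatives to (S)-α-ionone A2, then addition of a vinyl Grignard reagent and phosphonium salt formation to reach 13.
- Why the chosen plan is better: resolution discards the wrong half, and A2 must survive derivatisation and cleavage, both steps in which C6–H is exposed. In the chosen plan the sense at C6 is selected by the catalyst enantiomer in step 3 and relayed by a stereospecific mechanism. The step count of Alternative 1 is lower, but its material throughput is capped at half.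

**Alternative 2:** cut at C7=C8 and C7′=C8′.
- Forward key step: enantioselective protonation of the enolate of thioester A3 by a chiral amino alcohol, reduction to (S)-α-cyclocitral A4, and double olefination of A4 with a doubly functionalised C20 centre piece.
- Why the chosen plan is better: in A4 the stereocentre is α to the formyl group, so a basic olefination invites epimerisation and conjugation to the β isomer. The chiral proton source is stoichiometric, the E geometry of C7=C8 has to be made instead of inherited from 1, and the centre piece needs several steps where 14 is bought.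

**Alternative 3:** no C–C cut at all, end-group editing on the C40 level.
- Forward key step: double oxazaborolidine reduction of canthaxanthin A5 to (4R,4′R)-isozeaxanthin A6, then the double Mitsunobu/diazene transposition directly to 18.
- Why the chosen plan is better: in A6 the activated C4–O bond is allylic to an undecaene, so ionisation to a polyenyl cation should compete with SN2 displacement. The relay of configuration would then be lost, and elimination to retro-dehydro products would compete. A stereo-error at this stage also cannot be removed from a C40 hydrocarbon. In 6 the same carbinol is conjugated with an ester-terminated diene that disfavours the cation, and the steps are run on a soluble C15 ester.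

Key step: step 4

## Route

**Step 1**
Reactants: 1 β-ionone, (E)-4-(2,6,6-trimethylcyclohex-1-en-1-yl)but-3-en-2-one; 2 triethyl phosphonoacetate
Product: 4 ethyl (2E,4E)-3-methyl-5-(2,6,6-trimethylcyclohex-1-en-1-yl)penta-2,4-dienoate, via sodium phosphonate carbanion 3 (not isolated)
Conditions: NaH, THF, 0 °C to reflux; chromatography to remove the 2Z isomer
Reagents that add atoms: none
Why: Horner–Wadsworth–Emmons olefination of the methyl ketone with the stabilised carbanion; the reversible addition favours the 2E ester, and the minor 2Z isomer expected from a ketone is separated here so that C9=C10 is E from the start.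

**Step 2**
Reactants: 4 ethyl (2E,4E)-3-methyl-5-(2,6,6-trimethylcyclohex-1-en-1-yl)penta-2,4-dienoate
Product: 5 ethyl (2E,4E)-3-methyl-5-(2,6,6-trimethyl-3-oxocyclohex-1-en-1-yl)penta-2,4-dienoate
Conditions: t-BuOOH (5 equiv, in decane), Rh2(cap)4 (cap = caprolactamate, 1 mol %), K2CO3, CH2Cl2, rt
Reagents that add atoms: tert-butyl hydroperoxide, CC(C)(C)OO
Why: radical allylic C–H oxidation by tert-butylperoxyl radicals; the ring C4–H bonds are secondary and allylic to the whole trienoate and so are the weakest in 4, and the mixed peroxide formed at C4 collapses to the enone. The electron-poor dienoate is not epoxidised by this oxidant.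

**Step 3**
Reactants: 5 ethyl (2E,4E)-3-methyl-5-(2,6,6-trimethyl-3-oxocyclohex-1-en-1-yl)penta-2,4-dienoate
Product: 6 ethyl (2E,4E)-5-[(3R)-3-hydroxy-2,6,6-trimethylcyclohex-1-en-1-yl]-3-methylpenta-2,4-dienoate
Conditions: (S)-Me-CBS [(S)-1-methyl-3,3-diphenyltetrahydro-1H,3H-pyrrolo[1,2-c][1,3,2]oxazaborole] (0.2 equiv), catecholborane (1.8 equiv), toluene, −78 °C; MeOH quench, aqueous Na2CO3 wash
Reagents that add atoms: none
Why: Corey–Bakshi–Shibata reduction of a cyclic enone; the methyl-bearing enone carbon C5 acts as the large group and C3H2 as the small one, so the (S)-catalyst should deliver hydride to the face that gives the R carbinol (the (R)-catalyst would give the antipode). Catecholborane at −78 °C leaves the ester and the triene alone.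

**Step 4**
Reactants: 6 ethyl (2E,4E)-5-[(3R)-3-hydroxy-2,6,6-trimethylcyclohex-1-en-1-yl]-3-methylpenta-2,4-dienoate; 7 2-nitro-N′-(propan-2-ylidene)benzenesulfonohydrazide (IPNBSH)
Product: 11 ethyl (2E,4E)-3-methyl-5-[(1S)-2,6,6-trimethylcyclohex-2-en-1-yl]penta-2,4-dienoate, via Mitsunobu adduct 8 (not isolated), via free sulfonylhydrazine 9 (not isolated), via allylic diazene 10 (not isolated)
Conditions: PPh3, diethyl azodicarboxylate, THF, 0 °C to rt; then CF3CH2OH/H2O (1:1), rt
Reagents that add atoms: none
Why: The alcohol is activated as its oxyphosphonium ion and displaced at C4 by the sulfonamide nitrogen of 7 with inversion (Mitsunobu reaction) to give 8; trifluoroethanol–water cleaves the acetone hydrazone (9), 2-nitrobenzenesulfinic acid is eliminated to give the monoalkyl diazene 10, and 10 transfers its N–H hydrogen to C6 through a six-centre retro-ene transition state while N2 leaves and the double bond moves from C5=C6 to C4=C5. The closest known reaction type is the reductive 1,3-transposition of secondary cyclic allylic alcohols through allylic diazenes generated from arenesulfonylhydrazides, in its one-flask form with 7. No ring is closed; the only cyclic array is the six-membered pericyclic transition state of the retro-ene step. The new stereocentre C6 is controlled by the C4 carbinol alone: the displacement puts nitrogen on the face opposite to the former hydroxyl and the hydrogen is delivered suprafacially to C6 on the face of the C4–N bond, so 4R (position 3 in the name of 6) becomes 6S (position 1 in the name of 11). The step needs SN2 and not SN1 or SN2′ substitution: the dienoate ester conjugated with C5=C6 destabilises an allyl cation at C4, and C6 is fully substituted and flanked by the quaternary C1, so attack at the γ end is blocked. It needs hydrogen delivery to C6 only, which the geometry secures because only C6 can be reached from N–H through a six-membered array, the E double bond C7=C8 holding C8 out of range. The position of the ring double bond is fixed by the mechanism and made irreversible by loss of N2, so the non-conjugated ε isomer should form although the β isomer is more stable, and no acid or base able to return it is present.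

**Step 5**
Reactants: 11 ethyl (2E,4E)-3-methyl-5-[(1S)-2,6,6-trimethylcyclohex-2-en-1-yl]penta-2,4-dienoate
Product: 12 (2E,4E)-3-methyl-5-[(1S)-2,6,6-trimethylcyclohex-2-en-1-yl]penta-2,4-dien-1-ol
Conditions: i-Bu2AlH (2.2 equiv), CH2Cl2, −78 °C; aqueous potassium sodium tartrate
Reagents that add atoms: none
Why: 1,2-reduction of a conjugated ester by i-Bu2AlH at low temperature; the conditions are neither acidic nor basic enough to reach C6–H, and the isolated ring alkene is inert.

**Step 6**
Reactants: 12 (2E,4E)-3-methyl-5-[(1S)-2,6,6-trimethylcyclohex-2-en-1-yl]penta-2,4-dien-1-ol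
Product: 13 [(2E,4E)-3-methyl-5-[(1S)-2,6,6-trimethylcyclohex-2-en-1-yl]penta-2,4-dien-1-yl]triphenylphosphonium bromide
Conditions: PPh3·HBr, MeOH, 0 °C to rt
Reagents that add atoms: triphenylphosphine hydrobromide, [Br-].[PH+](c1ccccc1)(c1ccccc1)c1ccccc1
Why: phosphonium salt formation from an allylic alcohol: the buffered acid ionises the primary dienyl alcohol and triphenylphosphine captures the pentadienyl cation at its primary terminus to give the E,E salt, the standard entry to carotenoid C15 Wittig salts including those with an ε ring.

**Step 7**
Reactants: 13 [(2E,4E)-3-methyl-5-[(1S)-2,6,6-trimethylcyclohex-2-en-1-yl]penta-2,4-dien-1-yl]triphenylphosphonium bromide (two equivalents); 14 (2E,4E,6E)-2,7-dimethylocta-2,4,6-trienedial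
Product: 18 (6S,6′S)-ε,ε-carotene, via phosphorus ylide 15 (not isolated), via C25 monoaldehyde 16 (not isolated), via crude E/Z carotene mixture 17 (not isolated)
Conditions: NaOMe, MeOH/CH2Cl2, 0 °C to rt; then n-heptane, reflux under argon in the dark; crystallisation
Reagents that add atoms: none
Why: double Wittig olefination joins three components at C11=C12 and C11′=C12′; the semi-stabilised ylide gives E and Z isomers at the new bonds, and heating equilibrates them to the all-E isomer, which is the least soluble and crystallises. No stereocentre is formed, and methoxide is too weak a base to reach C6–H. Because two copies of the same enantioenriched half are joined, the minor enantiomer of 13 ends mainly in the meso diastereomer, so the enantiomeric purity of the chiral product should exceed that of 13.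

## Compound list

1 | β-ionone, (E)-4-(2,6,6-trimethylcyclohex-1-en-1-yl)but-3-en-2-one | CC(=O)/C=C/C1=C(C)CCCC1(C)C | starting material
2 | triethyl phosphonoacetate | CCOC(=O)CP(=O)(OCC)OCC | starting material
3 | sodium salt of the carbanion of triethyl phosphonoacetate | CCOC(=O)[CH-]P(=O)(OCC)OCC.[Na+] | intermediate
4 | ethyl (2E,4E)-3-methyl-5-(2,6,6-trimethylcyclohex-1-en-1-yl)penta-2,4-dienoate | CCOC(=O)/C=C(C)/C=C/C1=C(C)CCCC1(C)C | intermediate
5 | ethyl (2E,4E)-3-methyl-5-(2,6,6-trimethyl-3-oxocyclohex-1-en-1-yl)penta-2,4-dienoate | CCOC(=O)/C=C(C)/C=C/C1=C(C)C(=O)CCC1(C)C | intermediate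
6 | ethyl (2E,4E)-5-[(3R)-3-hydroxy-2,6,6-trimethylcyclohex-1-en-1-yl]-3-methylpenta-2,4-dienoate | CCOC(=O)/C=C(C)/C=C/C1=C(C)[C@H](O)CCC1(C)C | intermediate
7 | 2-nitro-N′-(propan-2-ylidene)benzenesulfonohydrazide (IPNBSH) | CC(C)=NNS(=O)(=O)c1ccccc1[N+](=O)[O-] | starting material
8 | ethyl (2E,4E)-3-methyl-5-[(3S)-2,6,6-trimethyl-3-[1-(2-nitrophenylsulfonyl)-2-(propan-2-ylidene)hydrazinyl]cyclohex-1-en-1-yl]penta-2,4-dienoate (Mitsunobu adduct) | CCOC(=O)/C=C(C)/C=C/C1=C(C)[C@@H](N(N=C(C)C)S(=O)(=O)c2ccccc2[N+](=O)[O-])CCC1(C)C | intermediate
9 | ethyl (2E,4E)-3-methyl-5-[(3S)-2,6,6-trimethyl-3-[1-(2-nitrophenylsulfonyl)hydrazinyl]cyclohex-1-en-1-yl]penta-2,4-dienoate | CCOC(=O)/C=C(C)/C=C/C1=C(C)[C@@H](N(N)S(=O)(=O)c2ccccc2[N+](=O)[O-])CCC1(C)C | intermediate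
10 | ethyl (2E,4E)-5-[(3S)-3-diazenyl-2,6,6-trimethylcyclohex-1-en-1-yl]-3-methylpenta-2,4-dienoate (allylic diazene) | CCOC(=O)/C=C(C)/C=C/C1=C(C)[C@@H](N=N)CCC1(C)C | intermediate
11 | ethyl (2E,4E)-3-methyl-5-[(1S)-2,6,6-trimethylcyclohex-2-en-1-yl]penta-2,4-dienoate | CCOC(=O)/C=C(C)/C=C/[C@@H]1C(C)=CCCC1(C)C | intermediate
12 | (2E,4E)-3-methyl-5-[(1S)-2,6,6-trimethylcyclohex-2-en-1-yl]penta-2,4-dien-1-ol | OC/C=C(C)/C=C/[C@@H]1C(C)=CCCC1(C)C | intermediate
13 | [(2E,4E)-3-methyl-5-[(1S)-2,6,6-trimethylcyclohex-2-en-1-yl]penta-2,4-dien-1-yl]triphenylphosphonium bromide | CC1=CCCC(C)(C)[C@@H]1/C=C/C(C)=C/C[P+](c1ccccc1)(c1ccccc1)c1ccccc1.[Br-] | intermediate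
14 | (2E,4E,6E)-2,7-dimethylocta-2,4,6-trienedial | O=C/C(C)=C/C=C/C=C(C)/C=O | starting material
15 | phosphorus ylide of 13 | CC1=CCCC(C)(C)[C@@H]1/C=C/C(C)=C/C=P(c1ccccc1)(c1ccccc1)c1ccccc1 | intermediate
16 | (2E,4E,6E,10E,12E)-2,7,11-trimethyl-13-[(1S)-2,6,6-trimethylcyclohex-2-en-1-yl]trideca-2,4,6,8,10,12-hexaenal, E/Z mixture at the new C8=C9 bond | CC1=CCCC(C)(C)[C@@H]1/C=C/C(C)=C/C=CC(/C)=C/C=C/C=C(C)/C=O | intermediate
17 | (6S,6′S)-ε,ε-carotene as the crude mixture of E and Z isomers at C11=C12 and C11′=C12′ | CC1=CCCC(C)(C)[C@@H]1/C=C/C(C)=C/C=CC(/C)=C/C=C/C=C(\C)C=C/C=C(C)/C=C/[C@@H]1C(C)=CCCC1(C)C | intermediate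
18 | (6S,6′S)-ε,ε-carotene, all-E | CC1=CCCC(C)(C)[C@@H]1/C=C/C(C)=C/C=C/C(C)=C/C=C/C=C(C)/C=C/C=C(C)/C=C/[C@@H]1C(C)=CCCC1(C)C | target

## Step count and risks

Total step count: 7. Longest linear sequence: 7 steps (1 to 18); 14 enters in the last step.

**Step 4 (key step).**
- What may go wrong: ionisation of the C4 oxyphosphonium ion, or E2 elimination toward C3, in competition with displacement by the bulky sulfonamide nitrogen, whose approach is hindered by the C5 methyl group. This would erode the inversion at C4 and hence the configuration at C6, or divert material to a triene.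
- Fallback, from 6 back to 11: 6 is formylated (formic acid, dicyclohexylcarbodiimide, 4-dimethylaminopyridine) to the (R)-allylic formate F1. F1 is treated with Pd(OAc)2 and PBu3 in dioxane at rt. Zerovalent palladium formed in the flask ionises the formate with inversion, CO2 leaves the palladium formate, and the hydride is transferred to the more substituted allyl terminus C6 on the metal-bearing face. This is formate hydrogenolysis with allylic transposition, a reaction used to set ring CH centres. Hydrogen again arrives anti to the former oxygen, so 11 results with the same 6S sense.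

**Step 2.**
- What may go wrong: addition of peroxyl radicals to the triene, or hydrogen abstraction from the C5 or C9 methyl groups in competition with C4, and over-oxidation.
- Fallback, from 4 back to 5: Wohl–Ziegler bromination of 4 with N-bromosuccinimide (CCl4, CaCO3) gives the racemic 4-bromide F2, as known for β-ionone-type rings. F2 is oxidised with N-methylmorpholine N-oxide and NaHCO3 in acetonitrile (Kornblum-type oxidation of an allylic bromide) to 5.

**Step 3.**
- What may go wrong: insufficient facial discrimination if the catalyst does not differentiate the C5 branch from C3H2 well enough, or conjugate hydride delivery to the trienone.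
- Fallback, from 5 back to 6: Luche reduction of 5 (NaBH4, CeCl3, MeOH) gives the racemic carbinol F3. Acylation of F3 with vinyl acetate and Candida antarctica lipase B is expected, by the empirical rule for secondary alcohols, to convert the R enantiomer to the (R)-acetate F4 and leave the (S)-carbinol F5. After separation, F5 is esterified with acetic acid under Mitsunobu conditions (inversion) to more F4. Ethanolysis of F4 (K2CO3, EtOH) gives 6, so both enantiomers of F3 are used.

**Step 6.**
- What may go wrong: acid-induced migration of the ring double bond into conjugation, or proton loss from C6 of the pentadienyl cation; both destroy the stereocentre.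
- Fallback, from 12 back to 13: Appel bromination of 12 (CBr4, PPh3, CH2Cl2, −20 °C) gives the primary allylic bromide F6 without a free cation. F6 is treated with PPh3 in ethyl acetate at rt to give 13.

## Further compounds

F1 | step 4 | ethyl (2E,4E)-5-[(3R)-3-(formyloxy)-2,6,6-trimethylcyclohex-1-en-1-yl]-3-methylpenta-2,4-dienoate | CCOC(=O)/C=C(C)/C=C/C1=C(C)[C@H](OC=O)CCC1(C)C
F2 | step 2 | ethyl (2E,4E)-5-(3-bromo-2,6,6-trimethylcyclohex-1-en-1-yl)-3-methylpenta-2,4-dienoate, racemic | CCOC(=O)/C=C(C)/C=C/C1=C(C)C(Br)CCC1(C)C
F3 | step 3 | ethyl (2E,4E)-5-(3-hydroxy-2,6,6-trimethylcyclohex-1-en-1-yl)-3-methylpenta-2,4-dienoate, racemic | CCOC(=O)/C=C(C)/C=C/C1=C(C)C(O)CCC1(C)C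
F4 | step 3 | ethyl (2E,4E)-5-[(3R)-3-acetoxy-2,6,6-trimethylcyclohex-1-en-1-yl]-3-methylpenta-2,4-dienoate | CCOC(=O)/C=C(C)/C=C/C1=C(C)[C@H](OC(C)=O)CCC1(C)C
F5 | step 3 | ethyl (2E,4E)-5-[(3S)-3-hydroxy-2,6,6-trimethylcyclohex-1-en-1-yl]-3-methylpenta-2,4-dienoate | CCOC(=O)/C=C(C)/C=C/C1=C(C)[C@@H](O)CCC1(C)C
F6 | step 6 | (6S)-6-[(1E,3E)-5-bromo-3-methylpenta-1,3-dien-1-yl]-1,5,5-trimethylcyclohex-1-ene | CC1=CCCC(C)(C)[C@@H]1/C=C/C(C)=C/CBr
A1 | alternative 1 | racemic α-ionone, (E)-4-(2,6,6-trimethylcyclohex-2-en-1-yl)but-3-en-2-one | CC(=O)/C=C/C1C(C)=CCCC1(C)C
A2 | alternative 1 | (S)-α-ionone, (E)-4-[(1S)-2,6,6-trimethylcyclohex-2-en-1-yl]but-3-en-2-one | CC(=O)/C=C/[C@@H]1C(C)=CCCC1(C)C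
A3 | alternative 2 | S-phenyl (1S)-2,6,6-trimethylcyclohex-2-ene-1-carbothioate | O=C(Sc1ccccc1)[C@@H]1C(C)=CCCC1(C)C
A4 | alternative 2 | (S)-α-cyclocitral, (1S)-2,6,6-trimethylcyclohex-2-ene-1-carbaldehyde | O=C[C@@H]1C(C)=CCCC1(C)C
A5 | alternative 3 | canthaxanthin, all-E-β,β-carotene-4,4′-dione | CC1=C(/C=C/C(C)=C/C=C/C(C)=C/C=C/C=C(C)/C=C/C=C(C)/C=C/C2=C(C)C(=O)CCC2(C)C)C(C)(C)CCC1=O
A6 | alternative 3 | (4R,4′R)-isozeaxanthin, all-E-(4R,4′R)-β,β-carotene-4,4′-diol | CC1=C(/C=C/C(C)=C/C=C/C(C)=C/C=C/C=C(C)/C=C/C=C(C)/C=C/C2=C(C)[C@H](O)CCC2(C)C)C(C)(C)CC[C@H]1O
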